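Everything rests on opening the 4-bromofuran-2(5H)-one ring to an acyclic alkyne: ring carbons C3 and C4 are the two alkyne carbons, carbonyl C2 is carbon monoxide, O1 is a propargylic hydroxyl on C5 and the C4 bromine is bromide. One bromopalladation–cyclocarbonylation at divalent palladium thus makes C4–Br, C3–C2 and C2–O1 and closes the ring. Its precursor is a (5R)-1,1-dibromooct-3-yne-2,5-diol whose stereocentre oxygen already carries the acetate, leaving one free hydroxyl beside the dibromomethyl group. The lone stereocentre comes from (R)-hex-1-yn-3-ol and is never touched; a final E1cB loss of HBr gives the Z-bromomethylene.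

Key step: step 4

Assumption: (R)-hex-1-yn-3-ol is taken as a catalogue compound in enantioenriched form; O1 and C2–C5 number the furanone ring, C1' is the acetoxy-bearing side-chain carbon, and the carbinol next to the dibromomethyl group is carried as both epimers because step 5 destroys that centre.

Step 1
Reactants: 1 (R)-hex-1-yn-3-ol; 2 N,N-dimethylformamide
Product: 5 (R)-4-hydroxyhept-2-ynal, via dilithium alkoxide–acetylide 3 (not isolated), via dilithium hemiaminal alkoxide 4 (not isolated)
Conditions: n-BuLi (2.1 equiv), THF, −78 to −20 °C; 2 (3 equiv), −78 °C to rt; inverse quench into aq KH2PO4/MTBE, 0 °C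
Reagents that add atoms: N,N-dimethylformamide, CN(C)C=O
Why: Formylation of an alkynyllithium with DMF: the alkoxide–acetylide 3 adds once because the hemiaminal alkoxide 4 persists until the buffered inverse quench, which releases the aldehyde while keeping the liberated dimethylamine protonated and away from the ynal; the stereocentre is only deprotonated at oxygen and keeps its R configuration.

Step 2
Reactants: 5 (R)-4-hydroxyhept-2-ynal; 6 acetic anhydride
Product: 7 (R)-1-oxohept-2-yn-4-yl acetate
Conditions: 6 (1.2 equiv), pyridine, CH2Cl2, 0 °C
Reagents that add atoms: acetic anhydride, CC(=O)OC(C)=O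
Why: O-Acylation of a secondary alcohol with an anhydride and a weak amine base: pyridine without DMAP at 0 °C is chosen because the propargylic hydrogen of a γ-hydroxy ynal is vinylogously acidic and stronger or more nucleophilic amines could isomerise the ynal or add to it; the C–O bond at the stereocentre is not broken, so the configuration is retained.

Step 3
Reactants: 7 (R)-1-oxohept-2-yn-4-yl acetate; 8 dibromomethane
Product: 10 (5R)-1,1-dibromo-2-hydroxyoct-3-yn-5-yl acetate (both C2 epimers), via dibromomethyllithium 9 (not isolated)
Conditions: 8 (1.3 equiv), LiN(i-Pr)2 (1.15 equiv), THF, −95 °C; then 7, −95 °C; AcOH/THF quench at −95 °C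
Reagents that add atoms: dibromomethane, BrCBr
Why: 1,2-Addition of a lithium carbenoid to an aldehyde: at −95 °C the preformed dibromomethyllithium 9 should attack the ynal carbonyl far faster than the acetate, the cold acidic quench stops the β-bromo alkoxide from closing to a bromo-epoxide, and the new carbinol centre forms without control, which is acceptable because step 5 removes it.

Step 4
Reactants: 10 (5R)-1,1-dibromo-2-hydroxyoct-3-yn-5-yl acetate (both C2 epimers); 11 carbon monoxide; 12 CuBr2 (copper dibromide)
Product: 15 (R)-1-[4-bromo-5-(dibromomethyl)-2-oxo-2,5-dihydrofuran-3-yl]butyl acetate (both C5 epimers), via alkenylpalladium bromide 13 (not isolated), via acylpalladium bromide 14 (not isolated)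
Conditions: PdBr2 (5 mol %), 12 (3 equiv), 11 (1 atm), MeCN, rt
Reagents that add atoms: carbon monoxide, [C-]#[O+]; copper dibromide, Br[Cu]Br
Why: Divalent palladium binds the alkyne and bromide adds anti at C4, giving alkenylpalladium bromide 13 with the metal on C3 (where the acetate carbonyl can chelate it); CO then inserts to acylpalladium bromide 14, whose acyl group lies cis to the C5 carbinol, and the hydroxyl displaces the metal to give 15, HBr and zerovalent palladium, which two equivalents of CuBr2 return to the divalent state. The closest known reaction type is the PdX2/CuX2 halopalladation–cyclocarbonylation of 2-alkyn-1-ols to 4-halofuran-2(5H)-ones. The ring closes by 5-exo-trig acyl substitution, O1 attacking C2. No stereocentre is created: C1' is a spectator whose C–O bond is never broken, and C5 stays an epimeric mixture that step 5 erases. The step needs bromine at C4, CO at C3 and anti addition; bromopalladation is reversible and, with the other oxygen capped as an acid-stable acetate, only the anti adduct metallated at C3 can end in a five-membered lactone. MeCN and the high bromide concentration should favour external anti attack over the syn pathway, which would lead to a four-membered lactone.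

Step 5
Reactants: 15 (R)-1-[4-bromo-5-(dibromomethyl)-2-oxo-2,5-dihydrofuran-3-yl]butyl acetate (both C5 epimers)
Product: 17 (R)-1-[(5Z)-4-bromo-5-(bromomethylidene)-2-oxo-2,5-dihydrofuran-3-yl]butyl acetate, via triethylammonium furan-2-olate 16 (not isolated)
Conditions: Et3N (1.2 equiv), CH2Cl2, −20 to 0 °C
Reagents that add atoms: none
Why: E1cB dehydrobromination: triethylamine removes the acidic γ-hydrogen at C5 to give the furan-2-olate 16, which expels bromide from the dibromomethyl group (a far better leaving group than the C1' acetate) with the remaining bromine turned away from the C4 bromine and towards O1, so the more stable Z-bromomethylene isomer should form while C1' is untouched.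

Compound list
1 | (R)-hex-1-yn-3-ol | CCC[C@@H](O)C#C | starting material
2 | N,N-dimethylformamide | CN(C)C=O | starting material
3 | dilithium (R)-hex-1-yn-1-id-3-olate (alkoxide–acetylide of 1) | CCC[C@@H]([O-])C#[C-].[Li+].[Li+] | intermediate
4 | dilithium (4R)-1-(dimethylamino)hept-2-yne-1,4-diolate (hemiaminal alkoxide) | CCC[C@@H]([O-])C#CC([O-])N(C)C.[Li+].[Li+] | intermediate
5 | (R)-4-hydroxyhept-2-ynal | CCC[C@@H](O)C#CC=O | intermediate
6 | acetic anhydride | CC(=O)OC(C)=O | starting material
7 | (R)-1-oxohept-2-yn-4-yl acetate | CCC[C@@H](OC(C)=O)C#CC=O | intermediate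
8 | dibromomethane | BrCBr | starting material
9 | dibromomethyllithium | [Li]C(Br)Br | intermediate
10 | (5R)-1,1-dibromo-2-hydroxyoct-3-yn-5-yl acetate (both C2 epimers) | CCC[C@@H](OC(C)=O)C#CC(O)C(Br)Br | intermediate
11 | carbon monoxide | [C-]#[O+] | starting material
12 | CuBr2 (copper dibromide) | Br[Cu]Br | starting material
13 | alkenylpalladium bromide from anti bromopalladation of 10 (divalent palladium on C3, bromine on C4) | CCC[C@@H](OC(C)=O)/C([Pd]Br)=C(\Br)C(O)C(Br)Br | intermediate
14 | acylpalladium bromide from CO insertion into 13 | CCC[C@@H](OC(C)=O)/C(C(=O)[Pd]Br)=C(\Br)C(O)C(Br)Br | intermediate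
15 | (R)-1-[4-bromo-5-(dibromomethyl)-2-oxo-2,5-dihydrofuran-3-yl]butyl acetate (both C5 epimers) | CCC[C@@H](OC(C)=O)C1=C(Br)C(C(Br)Br)OC1=O | intermediate
16 | triethylammonium 3-[(1R)-1-acetoxybutyl]-4-bromo-5-(dibromomethyl)furan-2-olate | CCC[C@@H](OC(C)=O)C1=C([O-])OC(C(Br)Br)=C1Br.CC[NH+](CC)CC | intermediate
17 | (R)-1-[(5Z)-4-bromo-5-(bromomethylidene)-2-oxo-2,5-dihydrofuran-3-yl]butyl acetate | CCC[C@@H](OC(C)=O)C1=C(Br)/C(=C/Br)OC1=O | target

Total step count: 5
Longest linear sequence: 5 steps (1 to 17)

Steps most likely to fail

Step 4. The bromopalladation may run syn or place the metal on C4, which would divert the acylpalladium into a four-membered lactone. The alkenylpalladium may also lose the neighbouring acetate by β-elimination before CO inserts, or CuBr2 may simply dibrominate the alkyne. The fallback sets out from 10 and returns at 15. The free hydroxyl of 10 is mesylated (MsCl, Et3N, CH2Cl2, −40 °C) to (5R)-1,1-dibromo-2-(methanesulfonyloxy)oct-3-yn-5-yl acetate F1. Pd(PPh3)4 (zerovalent palladium) under CO in THF/H2O should then displace the mesylate in SN2' fashion and carbonylate the allenylpalladium at the future C3, giving 2-[(1R)-1-acetoxybutyl]-5,5-dibromopenta-2,3-dienoic acid F2. CuBr2 in aqueous acetone should bromolactonise this 2,3-allenoic acid, with bromine going to the central allene carbon and the carboxylate oxygen to the terminus bearing the dibromomethyl group, which delivers 15. Both are known reaction types, and the ring then closes through O1–C5 instead of O1–C2.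

Step 3. The lithium carbenoid may attack the acetate carbonyl, or deprotonate the propargylic position (vinylogous to the aldehyde) with erosion of configuration at C1'. The β-bromo alkoxide may also collapse to a bromo-epoxide if the mixture warms before the quench. The fallback sets out from 1 and returns at 15, keeping esters away from all organolithium chemistry. TBSCl and imidazole give (R)-tert-butyl(hex-1-yn-3-yloxy)dimethylsilane F3. n-BuLi followed by DMF gives (R)-4-(tert-butyldimethylsilyloxy)hept-2-ynal F4. Dibromomethane with LiN(i-Pr)2 at −78 °C gives (5R)-1,1-dibromo-5-(tert-butyldimethylsilyloxy)oct-3-yn-2-ol F5. The PdBr2/CuBr2/CO step, run with propylene oxide as HBr scavenger to protect the silyl ether, should give (R)-4-bromo-3-[1-(tert-butyldimethylsilyloxy)butyl]-5-(dibromomethyl)furan-2(5H)-one F6. Ac2O with catalytic Bi(OTf)3 then exchanges the silyl ether directly for the acetate and gives 15.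

Step 2. The amine may isomerise the γ-hydroxy ynal through its vinylogously acidic propargylic hydrogen (redox isomerisation or loss of optical purity), or add in conjugate fashion and start oligomerisation before acylation is complete. The fallback sets out from 5 and returns at 7, masking the aldehyde while the alcohol is acylated. HC(OMe)3 in MeOH with catalytic pyridinium p-toluenesulfonate gives (R)-1,1-dimethoxyhept-2-yn-4-ol F7. Ac2O, pyridine and catalytic DMAP, now harmless, give (R)-1,1-dimethoxyhept-2-yn-4-yl acetate F8. Formic acid at rt cleaves the acetal without touching the acetate and gives 7.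

Further compounds
F1 | step 4 | (5R)-1,1-dibromo-2-(methanesulfonyloxy)oct-3-yn-5-yl acetate (both C2 epimers) | CCC[C@@H](OC(C)=O)C#CC(OS(C)(=O)=O)C(Br)Br
F2 | step 4 | 2-[(1R)-1-acetoxybutyl]-5,5-dibromopenta-2,3-dienoic acid (both allene epimers) | CCC[C@@H](OC(C)=O)C(C(=O)O)=C=CC(Br)Br
F3 | step 3 | (R)-tert-butyl(hex-1-yn-3-yloxy)dimethylsilane | CCC[C@@H](O[Si](C)(C)C(C)(C)C)C#C
F4 | step 3 | (R)-4-(tert-butyldimethylsilyloxy)hept-2-ynal | CCC[C@@H](O[Si](C)(C)C(C)(C)C)C#CC=O
F5 | step 3 | (5R)-1,1-dibromo-5-(tert-butyldimethylsilyloxy)oct-3-yn-2-ol (both C2 epimers) | CCC[C@@H](O[Si](C)(C)C(C)(C)C)C#CC(O)C(Br)Br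
F6 | step 3 | (R)-4-bromo-3-[1-(tert-butyldimethylsilyloxy)butyl]-5-(dibromomethyl)furan-2(5H)-one (both C5 epimers) | CCC[C@@H](O[Si](C)(C)C(C)(C)C)C1=C(Br)C(C(Br)Br)OC1=O
F7 | step 2 | (R)-1,1-dimethoxyhept-2-yn-4-ol | CCC[C@@H](O)C#CC(OC)OC
F8 | step 2 | (R)-1,1-dimethoxyhept-2-yn-4-yl acetate | CCC[C@@H](OC(C)=O)C#CC(OC)OC
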